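A small charge of X, 1.5 M, came first; the flask holds twice that.

| flask | X | remark | time |
|---|---|---|---|
| theta | 1.5 M | run made earlier |  |
| flask | 3.0 M |  | 8.0 h |

theta run (percent of the X charged)

| time / h | L / % | Z / % |
|---|---|---|
| 1.00 | 14.7 | 4.8 |
| 2.50 | 44.8 | 5.0 |
| 3.00 | 54.1 | 6.1 |
| 5.00 | 93.8 | 6.5 |
| 6.00 | 96.1 | 2.9 |
| 8.00 | 97.5 | 1.9 |

(each reading ± 0.5 percentage points)

* how much L there is at 8.0 h, in percent of the X charged
* concentration of Z in solution at 8.0 h, in percent of saturation

- a species is counted by the X in it: one G counts as two
- given per volume of solution although it is solid: X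
- the numbers in the tables scatter by 0.5 percentage points (one standard deviation)
- candidate steps: 2 Z -> G; X <-> Z; Z <-> L
- at the start none of X is in solution
- Z means what is dissolved; the solid is not counted in it

In the small run c_L + c_Z rose in a straight line from zero, so by 3.00 h X had entered solution at 0.301 M/h, the rate I call the feed. It held while the solid shrank, so I kept it in M/h for the larger charge. The line of c_L + c_Z stayed straight up to 5.00 h, where it stood at 100 %, so I took going into solution as the rate-limiting step. Saturation I could not read: the feed held while Z went from 4.8 % to 6.5 %.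

So the flask dissolves 2.41 M by 8.0 h, less than its charge of 3.0 M. Of that I left 0.0720 M in Z, the small run's reading at 1.00 h, and gave L the share it held of L and Z at 8.00 h, 98.1 %. L comes to 76.5 %.

The forecast gave 76 % of L and 10 % of saturation, holding that “Z sits well below saturation”. The flask gives 75.5 % and 6.27 %.

    2 Z → G (k = 0.0360 /M/h)
    X ⇌ Z, rate k2*(cs2 - [Z]) while solid is left; crystals form when [Z] > cs2 (solubility = 2.10 M, k = 0.150 /h)
    Z ⇌ L (K = 34.0, k = 4.40 /h)

The feed leaves 19.7 % of this flask's X solid at 8.0 h, and the flask holds 19.9 %. In the neighbouring flask, with 0.75 M of X, the same feed spends the solid in 2.49 h, sooner than 8.0 h, so I reckon L at the share 98.1 %. That flask holds L 97.0 %, Z 2.85 % and solid X 0 % at 8.00 h.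

The data stem from a simulated flask on assumed constants; the scatter is artificial.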